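**Plan** (abietane numbering: ring A = C1–C5, C10; ring B = C5–C10; aromatic ring C = C8, C9, C11–C14; lactone ring D = C4, C19(=O), O, C20, C10, C5)
- Enabling feature: C7 is a single carbonyl carbon held between aromatic C8 and the C6 methylene. Ring B can therefore be opened by removing C7 as CO, which cuts C7–C8 and C6–C7. This leaves a C8 iodide and an exocyclic C5=C6H2 alkene on the one-carbon bridge of the ring A/ring D bicycle.
- Cuts made before that one: hydroquinone back to the 11,12,14-trimethyl ether, and C5–H back to the C5=C6 enone.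
- Cuts made after it: C5=C6 (Wittig), C10–C20 and O–C19 (formaldehyde aldol, lactonisation), C9–C10 (ketone α-arylation), C4–C18 (methylation).
- Forward order: rings C and A are bought and functionalised, joined at C9–C10, then ring D closes, and ring B closes last.
- Stereochemistry: C4 comes from a valine auxiliary. C10 is relayed from C4, because only the cis hydroxymethyl ester can lactonise. C5 comes from electron-transfer reduction of the enone with protonation on the α face.

Key step: step 10

Assumption: the lithioenamine from D-valine tert-butyl ester in toluene–HMPA is taken to be methylated on the face that gives the (S)-keto ester; if the sense is the opposite, L-valine tert-butyl ester is used and nothing else changes.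

Step 1
Reactants: 1 1,2,4-trimethoxybenzene; 2 acetone
Product: 4 2-(2,3,6-trimethoxyphenyl)propan-2-ol, via 3-lithio-1,2,4-trimethoxybenzene 3 (not isolated)
Conditions: n-BuLi, THF, 0 °C to rt; 2, −78 °C to rt; H2O
Reagents that add atoms: none
Why: Directed ortho-metalation removes the hydrogen flanked by two methoxy groups (future C13), and the aryllithium adds 1,2 to acetone.

Step 2
Reactants: 4 2-(2,3,6-trimethoxyphenyl)propan-2-ol
Product: 5 3-isopropyl-1,2,4-trimethoxybenzene (future C11-OMe, C12-OMe, C13-isopropyl, C14-OMe; C8–H and C9–H free)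
Conditions: Et3SiH, CF3CO2H, CH2Cl2, 0 °C to rt
Reagents that add atoms: none
Why: Ionic hydrogenation, in which acid ionises the tertiary benzylic alcohol to a cation stabilised by two ortho methoxy groups and the silane delivers hydride to it.

Step 3
Reactants: 5 3-isopropyl-1,2,4-trimethoxybenzene
Product: 7 1-bromo-4-isopropyl-2,3,5-trimethoxybenzene (the C9 bromide), via C9 aryllithium 6 (not isolated)
Conditions: n-BuLi, TMEDA, Et2O, 0 °C to rt; BrCH2CH2Br, −78 °C to rt
Reagents that add atoms: 1,2-dibromoethane, BrCCBr
Why: Directed ortho-metalation with a bromine quench, which should favour C9–H (ortho to C11-OMe and meta to two further methoxy groups) over C8–H (one methoxy group para, and its ortho C14-OMe turned by the isopropyl group so that the methyl covers C8–H), the opposite of electrophilic selectivity.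

Step 4
Reactants: 8 methyl 2-oxocyclohexane-1-carboxylate; 9 D-valine tert-butyl ester
Product: 10 methyl 2-{[(2R)-1-tert-butoxy-3-methyl-1-oxobutan-2-yl]amino}cyclohex-1-ene-1-carboxylate
Conditions: BF3·OEt2 (cat.), toluene, reflux, Dean–Stark trap
Reagents that add atoms: none
Why: Acid-catalysed condensation of a β-keto ester with a primary amine gives the hydrogen-bonded enamino ester and leaves the valine stereocentre untouched.

Step 5
Reactants: 10 enamino ester
Product: 13 methyl (1S)-1-methyl-2-oxocyclohexane-1-carboxylate (C4 set), via lithioenamine 11 (not isolated), via C4-methylated imine 12 (not isolated)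
Conditions: LiN(i-Pr)2, toluene, −78 °C; HMPA; MeI, −78 °C; then 1 M aq citric acid, rt
Reagents that add atoms: iodomethane, CI; water, O
Why: Auxiliary-controlled alkylation of a chelated lithioenamine, in which lithium is held by the nitrogen and the two ester carbonyls and HMPA fills the last coordination site, shielding the face opposite the valine isopropyl group, so MeI attacks the Re face and sets the (S)-quaternary C4 before mild acid hydrolyses the imine and frees the auxiliary.

Step 6
Reactants: 13 methyl (1S)-1-methyl-2-oxocyclohexane-1-carboxylate; 7 C9 bromide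
Product: 14 methyl (1S,3RS)-3-(4-isopropyl-2,3,5-trimethoxyphenyl)-1-methyl-2-oxocyclohexane-1-carboxylate
Conditions: Pd(OAc)2 (3 mol %), XPhos (6 mol %), K3PO4, toluene, 90 °C
Reagents that add atoms: none
Why: Buchwald–Hartwig ketone α-arylation, where C10H2 is the only enolisable position, the bulky biarylphosphine accepts the ortho-methoxy bromide and stops at monoarylation, K3PO4 spares the non-enolisable β-keto ester from retro-Claisen cleavage, and the C10 epimer mixture is erased in the next step.

Step 7
Reactants: 14 α-aryl keto ester; 15 formaldehyde (monomer cracked from paraformaldehyde)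
Product: 18 (1S,5R)-5-(4-isopropyl-2,3,5-trimethoxyphenyl)-1-methyl-3-oxabicyclo[3.3.1]nonane-2,9-dione (C4 S, C10 R, ketone at C5), via lithium enolate 16 (not isolated), via lithium aldolate 17 (not isolated)
Conditions: LiN(SiMe3)2, THF, −78 to 0 °C; 15, −78 to 0 °C; AcOH
Reagents that add atoms: none
Why: Formaldehyde aldol followed by lactonisation (transesterification), in which the lithium-chelated ester lies in the enolate plane, the C4 methyl is pseudoaxial and formaldehyde should enter anti to it (cis to the ester), while any trans aldolate cannot lactonise and returns by retro-aldol, so C10 (R) is fixed by C4 through closure of ring D.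

Step 8
Reactants: 18 keto lactone
Product: 19 (1S,5R)-5-(4-isopropyl-2,3,5-trimethoxyphenyl)-1-methyl-9-methylidene-3-oxabicyclo[3.3.1]nonan-2-one
Conditions: Ph3PCH3Br, KN(SiMe3)2, toluene–THF, 0 °C, then 18, 60 °C
Reagents that add atoms: methyltriphenylphosphonium bromide, C[P+](c1ccccc1)(c1ccccc1)c1ccccc1.[Br-]
Why: Wittig methylenation, which should work because the bridge ketone has its flanking groups tied back and cannot enolise, bridge ketones of bicyclo[3.3.1]nonanes with a bridgehead ester are known to olefinate, and the neopentyl lactone carbonyl reacts more slowly with the ylide.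

Step 9
Reactants: 19 methylene lactone
Product: 20 (1S,5R)-5-(2-iodo-4-isopropyl-3,5,6-trimethoxyphenyl)-1-methyl-9-methylidene-3-oxabicyclo[3.3.1]nonan-2-one (C8 iodide, C5=C6H2)
Conditions: NIS, CF3CO2H (cat.), MeCN, 0 °C to rt, dark
Reagents that add atoms: N-iodosuccinimide, O=C1CCC(=O)N1I
Why: Electrophilic aromatic iodination at C8–H, the only aromatic hydrogen (ortho to C14-OMe, para to C12-OMe), which should out-compete the alkene because its iodonium ion forms reversibly and finds neither an allylic hydrogen nor an accessible nucleophile between the two quaternary carbons.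

Step 10
Reactants: 20 C8 iodide with C5 exocyclic methylene; 21 carbon monoxide
Product: 22 (4S,10R)-11,12,14-trimethoxy-7-oxoabieta-5,8,11,13-tetraen-19,20-olide
Conditions: Pd(OAc)2 (10 mol %), PPh3 (30 mol %), Et3N, CO (1 atm), dry MeCN–toluene, 85 °C
Reagents that add atoms: none
Why: Proposed new method: zerovalent palladium (formed from Pd(OAc)2 and PPh3) inserts into the strained C8 iodide bond, CO inserts at once because direct arylpalladation of the alkene could only be 4-exo or 5-endo, the aroylpalladium iodide adds across C5=C6 with acyl carbon C7 on the free CH2 terminus C6 and palladium on C5, and loss of the now ketone-acidified C6 hydrogen (syn β-hydride elimination once ring B flattens, or Et3N-assisted) releases the C5=C6–C7=O enone and zerovalent palladium. The closest known reaction type is the carbonylative Heck cyclisation (cyclic acylpalladation) of 1-iodo-2-alkenylbenzenes, which normally closes in the exo mode, so endo closure onto the bridge methylene of a bicyclo[3.3.1]nonane is an extrapolation. Ring B closes 6-endo-trig, forming C7–C8 and C6–C7. No stereocentre is created, and the quaternary centres C4 and C10 cannot epimerise. The selectivity needed is 6-endo over 5-exo: the rigid bicycle holds C9 in the alkene plane with C8 next to C6, the 5-exo mode would have to build a third contiguous quaternary carbon at C5 between C4 and C10, and the neopentyl-type C6–palladium species it would give has no β-hydrogen and, in a medium free of water, alcohols and N–H amines, no productive exit, whereas the endo adduct can eliminate. Iodide is kept on palladium (no silver or thallium salts) so that insertion stays under steric control.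

Step 11
Reactants: 22 enone
Product: 23 (4S,5R,10R)-11,12,14-trimethoxy-7-oxoabieta-8,11,13-trien-19,20-olide (5α-H, A/B trans)
Conditions: SmI2 (2.2 equiv), THF–MeOH, −78 °C
Reagents that add atoms: none
Why: Electron-transfer conjugate reduction of an aryl enone, in which two electrons place a carbanion (organosamarium) at C5 that should pyramidalise with its lone pair on the α face, anti to the electron-poor C4–C19 and C10–C20 bonds and with C6 leaning over the flat lactone bridge (one syn-axial hydrogen) rather than over C1–C3 (two), so protonation gives 5α-H (5R); water is excluded because it would switch on lactone reduction.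

Step 12
Reactants: 23 trimethyl ether ketone
Product: 24 (4S,5R,10R)-12-methoxy-7,11,14-trioxoabieta-8,12-dien-19,20-olide (11,14-quinone)
Conditions: (NH4)2Ce(NO3)6, MeCN–H2O, 0 °C
Reagents that add atoms: water, O
Why: Oxidative demethylation of a 1,4-dimethoxyarene by tetravalent cerium, where the para pair C11-OMe/C14-OMe leaves as methanol with water supplying the quinone oxygens, the C12 methoxy group survives as a vinylogous ester, and no stereocentre is touched.

Step 13
Reactants: 24 quinone
Product: 25 (4S,5R,10R)-11,14-dihydroxy-12-methoxy-7-oxoabieta-8,11,13-trien-19,20-olide (target)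
Conditions: Na2S2O4, EtOAc–H2O, rt, under argon
Reagents that add atoms: none
Why: Dithionite reduction of a quinone to its hydroquinone, whose C14–OH is held by a hydrogen bond to the C7 ketone, while ketone, lactone and stereocentres are inert.

**Compound list**
1 | 1,2,4-trimethoxybenzene | COc1ccc(OC)c(OC)c1 | starting material
2 | acetone | CC(C)=O | starting material
3 | 3-lithio-1,2,4-trimethoxybenzene | COc1ccc(OC)c([Li])c1OC | intermediate
4 | 2-(2,3,6-trimethoxyphenyl)propan-2-ol | COc1ccc(OC)c(C(C)(C)O)c1OC | intermediate
5 | 3-isopropyl-1,2,4-trimethoxybenzene | COc1ccc(OC)c(C(C)C)c1OC | intermediate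
6 | (4-isopropyl-2,3,5-trimethoxyphenyl)lithium | [Li]c1cc(OC)c(C(C)C)c(OC)c1OC | intermediate
7 | 1-bromo-4-isopropyl-2,3,5-trimethoxybenzene | Brc1cc(OC)c(C(C)C)c(OC)c1OC | intermediate
8 | methyl 2-oxocyclohexane-1-carboxylate | COC(=O)C1CCCCC1=O | starting material
9 | D-valine tert-butyl ester | CC(C)[C@@H](N)C(=O)OC(C)(C)C | starting material
10 | methyl 2-{[(2R)-1-tert-butoxy-3-methyl-1-oxobutan-2-yl]amino}cyclohex-1-ene-1-carboxylate | COC(=O)C1=C(N[C@H](C(C)C)C(=O)OC(C)(C)C)CCCC1 | intermediate
11 | N-lithio derivative of 10 | COC(=O)C1=C(N([Li])[C@H](C(C)C)C(=O)OC(C)(C)C)CCCC1 | intermediate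
12 | methyl (1S)-2-{[(2R)-1-tert-butoxy-3-methyl-1-oxobutan-2-yl]imino}-1-methylcyclohexane-1-carboxylate | COC(=O)[C@@]1(C)CCCCC1=N[C@H](C(C)C)C(=O)OC(C)(C)C | intermediate
13 | methyl (1S)-1-methyl-2-oxocyclohexane-1-carboxylate | O=C1CCCC[C@]1(C)C(=O)OC | intermediate
14 | methyl (1S,3RS)-3-(4-isopropyl-2,3,5-trimethoxyphenyl)-1-methyl-2-oxocyclohexane-1-carboxylate | O=C1C(c2cc(OC)c(C(C)C)c(OC)c2OC)CCC[C@]1(C)C(=O)OC | intermediate
15 | formaldehyde (from paraformaldehyde) | C=O | starting material
16 | lithium enolate of 14 (C5–O–Li, C5=C10) | [Li]OC1=C(c2cc(OC)c(C(C)C)c(OC)c2OC)CCC[C@]1(C)C(=O)OC | intermediate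
17 | lithium alkoxide of methyl (1S,3R)-3-(hydroxymethyl)-3-(4-isopropyl-2,3,5-trimethoxyphenyl)-1-methyl-2-oxocyclohexane-1-carboxylate | [Li]OC[C@]1(c2cc(OC)c(C(C)C)c(OC)c2OC)CCC[C@](C)(C(=O)OC)C1=O | intermediate
18 | (1S,5R)-5-(4-isopropyl-2,3,5-trimethoxyphenyl)-1-methyl-3-oxabicyclo[3.3.1]nonane-2,9-dione | COc1c(OC)c(cc(OC)c1C(C)C)[C@]12CCC[C@](C)(C(=O)OC1)C2=O | intermediate
19 | (1S,5R)-5-(4-isopropyl-2,3,5-trimethoxyphenyl)-1-methyl-9-methylidene-3-oxabicyclo[3.3.1]nonan-2-one | COc1c(OC)c(cc(OC)c1C(C)C)[C@]12CCC[C@](C)(C(=O)OC1)C2=C | intermediate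
20 | (1S,5R)-5-(2-iodo-4-isopropyl-3,5,6-trimethoxyphenyl)-1-methyl-9-methylidene-3-oxabicyclo[3.3.1]nonan-2-one | COc1c(OC)c(c(I)c(OC)c1C(C)C)[C@]12CCC[C@](C)(C(=O)OC1)C2=C | intermediate
21 | carbon monoxide | [C-]#[O+] | starting material
22 | (4S,10R)-11,12,14-trimethoxy-7-oxoabieta-5,8,11,13-tetraen-19,20-olide | COc1c(OC)c2c(c(OC)c1C(C)C)C(=O)C=C1[C@]23CCC[C@]1(C)C(=O)OC3 | intermediate
23 | (4S,5R,10R)-11,12,14-trimethoxy-7-oxoabieta-8,11,13-trien-19,20-olide | COc1c(OC)c2c(c(OC)c1C(C)C)C(=O)C[C@@H]1[C@]23CCC[C@]1(C)C(=O)OC3 | intermediate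
24 | (4S,5R,10R)-12-methoxy-7,11,14-trioxoabieta-8,12-dien-19,20-olide | COC1=C(C(C)C)C(=O)C2=C(C1=O)[C@]34CCC[C@](C)(C(=O)OC3)[C@@H]4CC2=O | intermediate
25 | (4S,5R,10R)-11,14-dihydroxy-12-methoxy-7-oxoabieta-8,11,13-trien-19,20-olide | COc1c(O)c2c(c(O)c1C(C)C)C(=O)C[C@@H]1[C@]23CCC[C@]1(C)C(=O)OC3 | target

**Step count**
Total step count: 13.
Longest linear sequence: 11 (steps 1–3, then 6–13).

**Steps most likely to fail**

1. Step 10.
- What may go wrong: the acyl group may transfer to the inner alkene carbon (5-exo). Alternatively the aroylpalladium may stall, because a tertiary C5–palladium bond between two quaternary carbons is costly, which would end in loss of iodine or decarbonylation.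
- Fallback: the event is split into two polar steps of known type, starting from 20.
- Iodine–magnesium exchange (iPrMgCl·LiCl, THF, −20 °C) followed by CO2 gives 5-isopropyl-3,4,6-trimethoxy-2-[(1S,5R)-1-methyl-9-methylidene-2-oxo-3-oxabicyclo[3.3.1]nonan-5-yl]benzoic acid F1.
- Treatment with (COCl)2 and catalytic DMF gives the corresponding aroyl chloride F2.
- SnCl4 in CH2Cl2 at −78 to 0 °C then triggers an intramolecular Darzens–Nenitzescu acylation of the alkene. The acylium ion bonds to C6 in the Markovnikov sense (tertiary cation at C5), and loss of the only available proton, at C6, gives the enone.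
- The route is rejoined at 22.

2. Step 11.
- What may go wrong: facial selectivity in the protonation at C5 may be poor, since the two bridges over the alkene faces differ only modestly. The C7 ketone may also be over-reduced.
- Fallback: ring D is opened so that the β face becomes clearly the more hindered one, starting from 22.
- KOH in aqueous MeOH–THF at 60 °C gives potassium (4S,10R)-20-hydroxy-11,12,14-trimethoxy-7-oxoabieta-5,8,11,13-tetraen-19-oate F3.
- TBSCl and imidazole in DMF convert the salt directly into the 20-O-TBS ether TBS ester F4.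
- With two freely rotating axial groups on the β face, hydrogenation (H2, Pd/C, EtOAc) should add from the α face, as in ordinary 5,6-dehydro-7-oxoabietanes, to give the 5α-H bis-silyl compound F5.
- Aqueous HCl in THF removes both silyl groups, and the 1,3-diaxial hydroxy acid relactonises.
- The route is rejoined at 23.

3. Step 9.
- What may go wrong: substitution may be slow at the position squeezed between C14-OMe and the bridgehead-bearing C9. Attack of the iodinating agent on the alkene, or acid-induced loss of iodine from the crowded product, could then compete.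
- Fallback: iodine is introduced before C10 becomes quaternary and before the alkene exists, starting from 14.
- NIS in MeCN gives methyl (1S,3RS)-3-(2-iodo-4-isopropyl-3,5,6-trimethoxyphenyl)-1-methyl-2-oxocyclohexane-1-carboxylate F6.
- The conditions of step 7 give (1S,5R)-5-(2-iodo-4-isopropyl-3,5,6-trimethoxyphenyl)-1-methyl-3-oxabicyclo[3.3.1]nonane-2,9-dione F7.
- The Wittig conditions of step 8 then install the methylene group.
- The route is rejoined at 20.

Further compounds
F1 | step 10 | 5-isopropyl-3,4,6-trimethoxy-2-[(1S,5R)-1-methyl-9-methylidene-2-oxo-3-oxabicyclo[3.3.1]nonan-5-yl]benzoic acid | COc1c(OC)c(c(C(=O)O)c(OC)c1C(C)C)[C@]12CCC[C@](C)(C(=O)OC1)C2=C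
F2 | step 10 | 5-isopropyl-3,4,6-trimethoxy-2-[(1S,5R)-1-methyl-9-methylidene-2-oxo-3-oxabicyclo[3.3.1]nonan-5-yl]benzoyl chloride | COc1c(OC)c(c(C(=O)Cl)c(OC)c1C(C)C)[C@]12CCC[C@](C)(C(=O)OC1)C2=C
F3 | step 11 | potassium (4S,10R)-20-hydroxy-11,12,14-trimethoxy-7-oxoabieta-5,8,11,13-tetraen-19-oate | COc1c(OC)c2c(c(OC)c1C(C)C)C(=O)C=C1[C@]2(CO)CCC[C@]1(C)C(=O)[O-].[K+]
F4 | step 11 | tert-butyldimethylsilyl (4S,10R)-20-(tert-butyldimethylsilyloxy)-11,12,14-trimethoxy-7-oxoabieta-5,8,11,13-tetraen-19-oate | COc1c(OC)c2c(c(OC)c1C(C)C)C(=O)C=C1[C@]2(CO[Si](C)(C)C(C)(C)C)CCC[C@]1(C)C(=O)O[Si](C)(C)C(C)(C)C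
F5 | step 11 | tert-butyldimethylsilyl (4S,5R,10R)-20-(tert-butyldimethylsilyloxy)-11,12,14-trimethoxy-7-oxoabieta-8,11,13-trien-19-oate | COc1c(OC)c2c(c(OC)c1C(C)C)C(=O)C[C@@H]1[C@]2(CO[Si](C)(C)C(C)(C)C)CCC[C@]1(C)C(=O)O[Si](C)(C)C(C)(C)C
F6 | step 9 | methyl (1S,3RS)-3-(2-iodo-4-isopropyl-3,5,6-trimethoxyphenyl)-1-methyl-2-oxocyclohexane-1-carboxylate | O=C1C(c2c(I)c(OC)c(C(C)C)c(OC)c2OC)CCC[C@]1(C)C(=O)OC
F7 | step 9 | (1S,5R)-5-(2-iodo-4-isopropyl-3,5,6-trimethoxyphenyl)-1-methyl-3-oxabicyclo[3.3.1]nonane-2,9-dione | COc1c(OC)c(c(I)c(OC)c1C(C)C)[C@]12CCC[C@](C)(C(=O)OC1)C2=O
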